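## The problem

Compound 28 is a (2S)-flavanone whose ring A keeps a single hydrogen (C6). C4a carries the ring-C ketone, C5, C7 and C8a carry oxygen, and C8, between the C7 and C8a oxygens, carries a branched ten-carbon chain. Ring C is joined to ring A through O1–C8a and C4–C4a, and only the oxygen on C8a may become O1. Closure through the C5 oxygen would give the 6-alkyl isomer, so the three oxygens must be told apart before ring C exists. The two stereocentres, C2 (S) and C2'' (R), are five bonds apart and cannot control one another: C2'' has to be bought and C2 has to be set by a catalyst. C2 is configurationally fragile, because base reopens ring C by retro-oxa-Michael reaction to the chalcone. The side chain is acid-sensitive: a protonated isopropenyl group is captured by a flanking phenolic oxygen to give a dimethylchroman, and the tertiary alcohol at C5'' dehydrates. The alkene also forbids hydrogenolysis. The key step rests on the position of C8 between two oxygenated carbons with the third oxygen meta. That is the pattern formed when a ketene carbon (C8a) is joined to the two carbons of an ynol ether (C8 and C7–O), with C6, C5 and C4a coming from a 3-oxygenated cyclobutenone. The chain C1''–C5'' with C2'' is C3–C4–C5–C6–C1 of (R)-limonene after cleavage of the ring alkene.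

## Retrosynthesis

**Unmasking (28 from 27 from 26).** No skeletal bond is cut. The oxygens on C7, C4' and C5'' are silyl ethers and fall together to buffered fluoride in the last step, which is neither basic (C2) nor strongly acidic (isopropenyl). The C5 oxygen is a 4-methoxybenzyl (PMB) ether. It is removed one step earlier from 26 by chelation to the C4 carbonyl, while O7 is still silylated, so no free phenol flanks the alkene when a Lewis acid is present.

**Ring C (26 from chalcone 25).** The O1–C2 bond is cut. The neighbouring cuts are C2–C1' (aryl addition to a chromone, hindered by the ortho methoxy group) and reduction of a flavone (which endangers the isopropenyl group). The oxa-Michael closure needs only the chalcone, and because O8a is the sole free hydroxyl of 25 the regiochemistry cannot go wrong. The forward step must set C2 under catalyst control and be stopped under kinetic control.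

**Aryl ketone (25 from bromophenol 19 and Weinreb amide 23).** The C4–C4a bond is cut. Acetylation and Fries rearrangement to C4a followed by aldol condensation was set aside. A Fries rearrangement needs a strong Lewis acid, which the isopropenyl group, the tertiary silyl ether and the PMB ether would not survive, and C6 (para to O8a) is open. Hydroxide-mediated condensation would also strip aryl silyl ethers. Instead C4a is marked with bromine and converted to an aryllithium, which takes the whole C4–C3–C2–ring B unit as the E-enamide 23. This divides 25 into two halves of similar size.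

**Marking C4a (19 from phenol 18).** The C4a–Br bond is cut. C4a is the only free position ortho to the hydroxyl, and C6 lies between the two bulky ethers. The forward step must be ortho-selective and stop at one bromine.

**Ring A (18 from siloxyalkyne 10 and cyclobutenone 13).** The C8a–C8 and C6–C7 bonds are cut, and with them the ring closure C8a–C4a. The obvious neighbour, C8-alkylation of a phloroglucinol, was rejected for three reasons: it needs a β-branched primary electrophile one carbon shorter than the limonene-derived chain, it must attack the most hindered ring position, and it leaves the three oxygens undifferentiated. The benzannulation makes C8 from an alkyne carbon and delivers OH on C8a, OTIPS on C7 and OPMB on C5 directly. The precursors are an acyclic alkyne and a four-carbon ring. The forward reaction must tolerate a 3-alkoxy group on the cyclobutenone.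

**Siloxyalkyne (10 from ester 7, back to (R)-limonene 1).** Ynolate formation from ester 7 by Kowalski homologation inserts one carbon (the future C8) between C1'' and the ester carbon (the future C7 with its oxygen). Ester 7 is reached from 1 by epoxidation (2), oxidative cleavage (3), aldehyde oxidation (4), esterification (5), methyl addition to the ketone (6) and silylation. The stereocentre of 1 is never α to a carbonyl group and is carried through unchanged.

**Cyclobutenone (13 from 11 and 12).** The vinylogous ester C–O bond is cut: ether exchange of 3-ethoxycyclobut-2-en-1-one 11 with 4-methoxybenzyl alcohol 12. PMB was chosen because it is thermally inert (no sigmatropic path, unlike allyl) and is removable without protic acid or hydrogen.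

**Ring-B unit (23 from 21 and 22; 21 from 20).** The C2=C3 bond is cut: Horner–Wadsworth–Emmons olefination of silylated aldehyde 21 (from 4-hydroxy-2-methoxybenzaldehyde 20) with phosphonate 22.

## Roads not taken

**Alternative 1:** Ring A is made last. The cut is C4a–C5. Heating dioxinone A2 would expel acetone, and the acylketene, enolised at C7, would close by 6π-electrocyclisation onto the C8a=C4a enol ether of a preformed (2S)-dihydropyranone to give A1.
- Merits: C2 is set early on a simple ring, arguably with more reliable enantiocontrol than a late oxa-Michael closure. No question arises about which oxygen closes ring C. The C5 and C7 hydroxyls appear free, so the ether cleavage of step 15 is not needed. In these three respects it is better than the chosen plan.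
- Weak points: A2 has to be assembled around C8, a hindered carbon flanked by two carbonyl-type groups. It must be C-alkylated with a β-branched primary electrophile that has one carbon fewer than the limonene chain. The benzylic ether at C2 must then survive thermolysis above 100 °C, and the free phenols of A1 form in the presence of an acylating ketene.
- Comparison: the chosen plan brings the chain in as an alkyne carbon, needs no alkylation at C8 and uses every carbon of the limonene fragment.

**Alternative 2:** The cuts are O1–C2 and C3–C4. A chiral phosphoric acid would ionise acetal A4 to an ortho-quinone methide that adds hydroxystyrene A5, giving 4-methoxyflavan A3 with C2 and a disposable C4 centre.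
- Merits: ring C and C2 are formed in one convergent catalytic step. A3 has no carbonyl, so C2 cannot racemise by ring opening. Here it is safer than the chosen plan at the corresponding stage.
- Weak points: A4 presupposes the pentasubstituted ring A with its chain, which is the hard part and is left unsolved. A quinone methide bearing three donor oxygens is a weak, reversibly formed electrophile. A Brønsted acid acts on a substrate with an isopropenyl group and a tertiary silyl ether. C4 must afterwards be brought to the ketone by benzylic oxidation, close to the doubly activated C2–H.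
- Comparison: the chosen plan reaches the C4 oxidation level directly and solves ring A. It must accept a reversible C–O bond formation at C2 in return.

**Alternative 3:** The cuts are C4a–C4, C4–C3 and O1–C2. PdCl2(PPh3)2 and an amine would couple iodophenol A7, carbon monoxide and arylacetylene A8 to flavone A6, and an asymmetric 1,4-reduction would follow.
- Merits: three bonds form in one robust step. A6 has no stereocentre to lose while protecting groups are handled. All oxygens are silylated, so a single deprotection suffices, one step fewer than in the chosen plan.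
- Weak points: A7 again requires ring A with its chain, plus a regioselective iodination. Five-membered (aurone) closure competes. Enantioselective conjugate reduction of a hindered 5-silyloxyflavone with an ortho-substituted aryl group has little support, and hydride or hydrogen catalysts threaten both the C4 carbonyl and the isopropenyl group.
- Comparison: both plans set C2 late. The chosen oxa-Michael closure leaves the alkene untouched and has closer precedent on 2'-hydroxychalcones.

Key step: step 9

Assumption: the quinidine-derived amine–thiourea of step 14 is taken to induce 2S; should it favour 2R, its quinine-derived pseudo-enantiomer replaces it without other change. Compounds 11 and 22 are taken as purchasable.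

Step 1
Reactants: 1 (R)-limonene
Product: 2 (4R)-1-methyl-4-(prop-1-en-2-yl)-7-oxabicyclo[4.1.0]heptane (limonene 1,2-oxide, both epoxide diastereomers)
Conditions: mCPBA (1.0 equiv), CH2Cl2, 0 °C
Reagents that add atoms: 3-chloroperbenzoic acid, O=C(OO)c1cccc(Cl)c1
Why: Prilezhaev epoxidation; the trisubstituted ring alkene is more electron-rich than the 1,1-disubstituted isopropenyl alkene and reacts first, C4 is untouched and both epoxide diastereomers serve the next step.

Step 2
Reactants: 2 limonene 1,2-oxide
Product: 3 (3R)-6-oxo-3-(prop-1-en-2-yl)heptanal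
Conditions: H5IO6, THF/H2O, 0 °C → rt
Reagents that add atoms: water, O
Why: Acid-mediated opening of the epoxide to the glycol and Malaprade glycol cleavage in one flask; the stereocentre is β to the new aldehyde and cannot epimerise.

Step 3
Reactants: 3 (3R)-6-oxo-3-(prop-1-en-2-yl)heptanal
Product: 4 (3R)-6-oxo-3-(prop-1-en-2-yl)heptanoic acid
Conditions: NaClO2, NaH2PO4, 2-methylbut-2-ene, t-BuOH/H2O, 0 °C → rt
Reagents that add atoms: sodium chlorite, [Na+].[O-]Cl=O
Why: Pinnick oxidation; chlorite oxidises only the aldehyde and the scavenger alkene intercepts hypochlorous acid before it can add to the isopropenyl group.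

Step 4
Reactants: 4 (3R)-6-oxo-3-(prop-1-en-2-yl)heptanoic acid
Product: 5 methyl (3R)-6-oxo-3-(prop-1-en-2-yl)heptanoate
Conditions: MeI, K2CO3, DMF, rt
Reagents that add atoms: iodomethane, CI
Why: Carboxylate O-alkylation (SN2); K2CO3 is too weak to enolise the ketone, so only the ester forms.

Step 5
Reactants: 5 methyl (3R)-6-oxo-3-(prop-1-en-2-yl)heptanoate
Product: 6 methyl (3R)-6-hydroxy-6-methyl-3-(prop-1-en-2-yl)heptanoate
Conditions: MeMgBr (1.05 equiv), THF, −78 °C
Reagents that add atoms: methylmagnesium bromide, C[Mg]Br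
Why: Grignard addition; at −78 °C the ketone is attacked much faster than the methyl ester, and one equivalent creates the carbinol carbon C5'' with its second methyl group.

Step 6
Reactants: 6 methyl (3R)-6-hydroxy-6-methyl-3-(prop-1-en-2-yl)heptanoate
Product: 7 methyl (3R)-6-methyl-3-(prop-1-en-2-yl)-6-(triethylsilyloxy)heptanoate
Conditions: TESOTf, 2,6-lutidine, CH2Cl2, −78 °C → 0 °C
Reagents that add atoms: triethylsilyl trifluoromethanesulfonate, CC[Si](CC)(CC)OS(=O)(=O)C(F)(F)F
Why: Silylation of a tertiary alcohol with a silyl triflate; the triethylsilyl ether shields the hydroxyl from the lithium bases and the ketene of later steps and is fluoride-labile at the end.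

Step 7
Reactants: 7 methyl (3R)-6-methyl-3-(prop-1-en-2-yl)-6-(triethylsilyloxy)heptanoate
Product: 10 triisopropyl{[(4R)-7-methyl-4-(prop-1-en-2-yl)-7-(triethylsilyloxy)oct-1-yn-1-yl]oxy}silane, via dibromo enolate 8 (not isolated), via lithium ynolate 9 (not isolated)
Conditions: CH2Br2, LiTMP (2.2 equiv), THF, −78 °C; n-BuLi, −78 °C → rt; TIPSCl, −78 °C → rt
Reagents that add atoms: dibromomethane, BrCBr; chlorotriisopropylsilane, CC(C)[Si](Cl)(C(C)C)C(C)C
Why: Kowalski ester homologation stopped at the ynolate: LiCHBr2 adds to the ester and methoxide is lost to give 8, bromine–lithium exchange and 1,2-shift of the alkyl group give 9, and the bulky silyl chloride captures 9 on oxygen; the inserted carbon becomes C8 and the former ester carbon becomes C7.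

Step 8
Reactants: 11 3-ethoxycyclobut-2-en-1-one; 12 4-methoxybenzyl alcohol
Product: 13 3-[(4-methoxybenzyl)oxy]cyclobut-2-en-1-one
Conditions: PPTS (cat.), PhMe, 50 °C, reduced pressure (−EtOH)
Reagents that add atoms: none
Why: Acid-catalysed transetherification of a vinylogous ester (addition of the alcohol to the protonated enone, then loss of ethanol); removing ethanol drives the equilibrium.

Step 9
Reactants: 10 triisopropyl{[(4R)-7-methyl-4-(prop-1-en-2-yl)-7-(triethylsilyloxy)oct-1-yn-1-yl]oxy}silane; 13 3-[(4-methoxybenzyl)oxy]cyclobut-2-en-1-one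
Product: 18 5-[(4-methoxybenzyl)oxy]-2-[(2R)-5-methyl-2-(prop-1-en-2-yl)-5-(triethylsilyloxy)hexyl]-3-(triisopropylsilyloxy)phenol, via vinylketene 14 (not isolated), via vinylcyclobutenone 15 (not isolated), via dienylketene 16 (not isolated), via cyclohexadienone 17 (not isolated)
Conditions: PhMe, 110 °C, sealed tube, 13 added in portions
Reagents that add atoms: none
Why: Thermal four-electron electrocyclic opening of the strained vinylogous ester 13 gives vinylketene 14, which the ynol silyl ether 10 traps in a [2+2] cycloaddition: the alkyl-bearing alkyne carbon is the nucleophilic terminus and bonds to the ketene carbonyl carbon (C8–C8a), the silyloxy carbon bonds to the ketene α-carbon (C7–C6), giving 15. A second four-electron opening of 15 gives dienylketene 16, whose thermal six-electron electrocyclisation joins the ketene carbon to the enol-ether CH2 terminus (C8a–C4a, the closure of ring A) to give dienone 17, and tautomerisation delivers phenol 18. This is the Danheiser benzannulation in its siloxyalkyne form, which gives resorcinol monosilyl ethers; the only extension is the 3-alkoxy group on the four-membered ring. No stereocentre is created: the ring CH of 15 is transient and C2'' is a spectator. The selectivity needed is regiochemical and is secured by the polarisation of the siloxyalkyne, which places C8 between the free hydroxyl and the silyl ether; the ketene prefers the ynol ether to the isopropenyl group because the former is far more nucleophilic. The alkoxy group on the future C5 is cross-conjugated to the ketene, so it should not quench the electrophilicity of 14, and it makes the CH2 terminus of 16 more nucleophilic for the closure. The medium is neutral, so the tertiary silyl ether, the PMB ether and the alkene survive, and the three oxygens emerge as OH (C8a), OTIPS (C7) and OPMB (C5). Portionwise addition of 13 keeps 14 dilute and limits its dimerisation and its acylation of 18.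

Step 10
Reactants: 18 5-[(4-methoxybenzyl)oxy]-2-[(2R)-5-methyl-2-(prop-1-en-2-yl)-5-(triethylsilyloxy)hexyl]-3-(triisopropylsilyloxy)phenol
Product: 19 2-bromo-3-[(4-methoxybenzyl)oxy]-6-[(2R)-5-methyl-2-(prop-1-en-2-yl)-5-(triethylsilyloxy)hexyl]-5-(triisopropylsilyloxy)phenol
Conditions: NBS (1.0 equiv), i-Pr2NH (cat.), CH2Cl2, −78 °C → 0 °C
Reagents that add atoms: N-bromosuccinimide, O=C1CCC(=O)N1Br
Why: Electrophilic aromatic bromination under secondary-amine catalysis, which delivers bromine ortho to a free phenolic hydroxyl through a hydrogen-bonded N-bromoamine; C4a is the only free ortho position, and C6 is shielded by the flanking OTIPS and OPMB groups.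

Step 11
Reactants: 20 4-hydroxy-2-methoxybenzaldehyde
Product: 21 2-methoxy-4-(triisopropylsilyloxy)benzaldehyde
Conditions: TIPSCl, imidazole, DMF, rt
Reagents that add atoms: chlorotriisopropylsilane, CC(C)[Si](Cl)(C(C)C)C(C)C
Why: Silylation of the phenol; the triisopropylsilyl ether withstands the phosphonate anion and the aryllithium of the next two steps.

Step 12
Reactants: 21 2-methoxy-4-(triisopropylsilyloxy)benzaldehyde; 22 diethyl {2-[methoxy(methyl)amino]-2-oxoethyl}phosphonate
Product: 23 (2E)-N-methoxy-3-[2-methoxy-4-(triisopropylsilyloxy)phenyl]-N-methylprop-2-enamide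
Conditions: NaH, THF, 0 °C → rt
Reagents that add atoms: none
Why: Horner–Wadsworth–Emmons olefination with a stabilised phosphonate, E-selective; it attaches C2, C3 and C4 to ring B with C4 at the Weinreb amide oxidation level.

Step 13
Reactants: 19 2-bromo-3-[(4-methoxybenzyl)oxy]-6-[(2R)-5-methyl-2-(prop-1-en-2-yl)-5-(triethylsilyloxy)hexyl]-5-(triisopropylsilyloxy)phenol; 23 (2E)-N-methoxy-3-[2-methoxy-4-(triisopropylsilyloxy)phenyl]-N-methylprop-2-enamide
Product: 25 (2E)-1-{2-hydroxy-6-[(4-methoxybenzyl)oxy]-3-[(2R)-5-methyl-2-(prop-1-en-2-yl)-5-(triethylsilyloxy)hexyl]-4-(triisopropylsilyloxy)phenyl}-3-[2-methoxy-4-(triisopropylsilyloxy)phenyl]prop-2-en-1-one, via dilithio phenoxide 24 (not isolated)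
Conditions: n-BuLi (2.05 equiv), THF, −78 °C; then 23, −78 °C → −20 °C; AcOH/aq. NH4Cl quench at −78 °C
Reagents that add atoms: none
Why: Bromine–lithium exchange on the lithium phenoxide gives the O,C-dilithio species 24, which adds 1,2 to the Weinreb amide (Weinreb ketone synthesis); the chelated tetrahedral adduct collapses only on the cold buffered quench, so neither over-addition nor base-mediated closure of the chalcone should occur.

Step 14
Reactants: 25 the chalcone of step 13
Product: 26 (2S)-5-[(4-methoxybenzyl)oxy]-2-[2-methoxy-4-(triisopropylsilyloxy)phenyl]-8-[(2R)-5-methyl-2-(prop-1-en-2-yl)-5-(triethylsilyloxy)hexyl]-7-(triisopropylsilyloxy)-2,3-dihydro-4H-chromen-4-one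
Conditions: quinidine-derived amine–thiourea, N-[3,5-bis(trifluoromethyl)phenyl]-N'-(9-deoxy-9-epi-quinidin-9-yl)thiourea (10 mol %), PhMe, 0 °C → rt
Reagents that add atoms: none
Why: Intramolecular oxa-Michael addition (6-endo-trig) under bifunctional cinchona amine–thiourea catalysis: the quinuclidine nitrogen activates the phenol, the thiourea binds the enone carbonyl and the catalyst decides the face of C2 (2S); C2'' is too remote to interfere, O8a is the only free hydroxyl so the regiochemistry is fixed, and the reaction is stopped before retro-addition can erode the configuration.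

Step 15
Reactants: 26 the protected flavanone of step 14
Product: 27 (2S)-5-hydroxy-2-[2-methoxy-4-(triisopropylsilyloxy)phenyl]-8-[(2R)-5-methyl-2-(prop-1-en-2-yl)-5-(triethylsilyloxy)hexyl]-7-(triisopropylsilyloxy)-2,3-dihydro-4H-chromen-4-one
Conditions: MgBr2·OEt2, Me2S, CH2Cl2, 0 °C → rt
Reagents that add atoms: none
Why: Chelation-assisted ether cleavage: MgBr2 bridges the C4 carbonyl and O5, the sulfide takes the benzylic carbon and so keeps the 4-methoxybenzyl cation from alkylating C6; O7 stays silylated, so no free phenol flanks the isopropenyl group while the Lewis acid is present.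

Step 16
Reactants: 27 the 5-hydroxyflavanone of step 15
Product: 28 (2S)-5,7-dihydroxy-2-(4-hydroxy-2-methoxyphenyl)-8-[(2R)-5-hydroxy-5-methyl-2-(prop-1-en-2-yl)hexyl]-2,3-dihydro-4H-chromen-4-one (target)
Conditions: HF·pyridine, pyridine, THF, 0 °C → rt
Reagents that add atoms: none
Why: Fluoride-mediated cleavage of the two aryl triisopropylsilyl ethers and the tertiary triethylsilyl ether; the pyridine-buffered reagent is neither basic enough to open ring C at C2 nor acidic enough to protonate the isopropenyl group.

## Compound list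

1 | (R)-limonene | C=C(C)[C@@H]1CCC(C)=CC1 | starting material
2 | (4R)-1-methyl-4-(prop-1-en-2-yl)-7-oxabicyclo[4.1.0]heptane, both epoxide diastereomers | C=C(C)[C@@H]1CCC2(C)OC2C1 | intermediate
3 | (3R)-6-oxo-3-(prop-1-en-2-yl)heptanal | C=C(C)[C@@H](CC=O)CCC(C)=O | intermediate
4 | (3R)-6-oxo-3-(prop-1-en-2-yl)heptanoic acid | C=C(C)[C@@H](CC(=O)O)CCC(C)=O | intermediate
5 | methyl (3R)-6-oxo-3-(prop-1-en-2-yl)heptanoate | C=C(C)[C@@H](CC(=O)OC)CCC(C)=O | intermediate
6 | methyl (3R)-6-hydroxy-6-methyl-3-(prop-1-en-2-yl)heptanoate | C=C(C)[C@@H](CC(=O)OC)CCC(C)(C)O | intermediate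
7 | methyl (3R)-6-methyl-3-(prop-1-en-2-yl)-6-(triethylsilyloxy)heptanoate | C=C(C)[C@@H](CC(=O)OC)CCC(C)(C)O[Si](CC)(CC)CC | intermediate
8 | lithium (4R)-1,1-dibromo-7-methyl-4-(prop-1-en-2-yl)-7-(triethylsilyloxy)oct-1-en-2-olate (dibromo enolate) | C=C(C)[C@@H](CC(O[Li])=C(Br)Br)CCC(C)(C)O[Si](CC)(CC)CC | intermediate (not isolated)
9 | lithium (4R)-7-methyl-4-(prop-1-en-2-yl)-7-(triethylsilyloxy)oct-1-yn-1-olate (ynolate) | C=C(C)[C@@H](CC#CO[Li])CCC(C)(C)O[Si](CC)(CC)CC | intermediate (not isolated)
10 | triisopropyl{[(4R)-7-methyl-4-(prop-1-en-2-yl)-7-(triethylsilyloxy)oct-1-yn-1-yl]oxy}silane | C=C(C)[C@@H](CC#CO[Si](C(C)C)(C(C)C)C(C)C)CCC(C)(C)O[Si](CC)(CC)CC | intermediate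
11 | 3-ethoxycyclobut-2-en-1-one | CCOC1=CC(=O)C1 | starting material
12 | 4-methoxybenzyl alcohol | COc1ccc(CO)cc1 | starting material
13 | 3-[(4-methoxybenzyl)oxy]cyclobut-2-en-1-one | O=C1C=C(OCc2ccc(OC)cc2)C1 | intermediate
14 | 3-[(4-methoxybenzyl)oxy]buta-1,3-dien-1-one (vinylketene) | C=C(OCc1ccc(OC)cc1)C=C=O | intermediate (not isolated)
15 | 4-{1-[(4-methoxybenzyl)oxy]ethenyl}-2-[(2R)-5-methyl-2-(prop-1-en-2-yl)-5-(triethylsilyloxy)hexyl]-3-(triisopropylsilyloxy)cyclobut-2-en-1-one, both C4 epimers | C=C(C)[C@H](CCC(C)(C)O[Si](CC)(CC)CC)CC1=C(O[Si](C(C)C)(C(C)C)C(C)C)C(C(=C)OCc2ccc(OC)cc2)C1=O | intermediate (not isolated)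
16 | (3E)-5-[(4-methoxybenzyl)oxy]-2-[(2R)-5-methyl-2-(prop-1-en-2-yl)-5-(triethylsilyloxy)hexyl]-3-(triisopropylsilyloxy)hexa-1,3,5-trien-1-one (dienylketene, ketene and enol-ether vinyl cis) | C=C(C)[C@H](CCC(C)(C)O[Si](CC)(CC)CC)CC(=C=O)/C(O[Si](C(C)C)(C(C)C)C(C)C)=C\C(=C)OCc1ccc(OC)cc1 | intermediate (not isolated)
17 | 5-[(4-methoxybenzyl)oxy]-2-[(2R)-5-methyl-2-(prop-1-en-2-yl)-5-(triethylsilyloxy)hexyl]-3-(triisopropylsilyloxy)cyclohexa-2,4-dien-1-one | C=C(C)[C@H](CCC(C)(C)O[Si](CC)(CC)CC)CC1=C(O[Si](C(C)C)(C(C)C)C(C)C)C=C(OCc2ccc(OC)cc2)CC1=O | intermediate (not isolated)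
18 | 5-[(4-methoxybenzyl)oxy]-2-[(2R)-5-methyl-2-(prop-1-en-2-yl)-5-(triethylsilyloxy)hexyl]-3-(triisopropylsilyloxy)phenol | C=C(C)[C@H](CCC(C)(C)O[Si](CC)(CC)CC)Cc1c(O)cc(OCc2ccc(OC)cc2)cc1O[Si](C(C)C)(C(C)C)C(C)C | intermediate
19 | 2-bromo-3-[(4-methoxybenzyl)oxy]-6-[(2R)-5-methyl-2-(prop-1-en-2-yl)-5-(triethylsilyloxy)hexyl]-5-(triisopropylsilyloxy)phenol | C=C(C)[C@H](CCC(C)(C)O[Si](CC)(CC)CC)Cc1c(O)c(Br)c(OCc2ccc(OC)cc2)cc1O[Si](C(C)C)(C(C)C)C(C)C | intermediate
20 | 4-hydroxy-2-methoxybenzaldehyde | COc1cc(O)ccc1C=O | starting material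
21 | 2-methoxy-4-(triisopropylsilyloxy)benzaldehyde | COc1cc(O[Si](C(C)C)(C(C)C)C(C)C)ccc1C=O | intermediate
22 | diethyl {2-[methoxy(methyl)amino]-2-oxoethyl}phosphonate | CCOP(=O)(CC(=O)N(C)OC)OCC | starting material
23 | (2E)-N-methoxy-3-[2-methoxy-4-(triisopropylsilyloxy)phenyl]-N-methylprop-2-enamide | COc1cc(O[Si](C(C)C)(C(C)C)C(C)C)ccc1/C=C/C(=O)N(C)OC | intermediate
24 | O,C-dilithio derivative of 19 (lithium at C4a, lithium phenoxide at O8a) | C=C(C)[C@H](CCC(C)(C)O[Si](CC)(CC)CC)Cc1c(O[Li])c([Li])c(OCc2ccc(OC)cc2)cc1O[Si](C(C)C)(C(C)C)C(C)C | intermediate (not isolated)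
25 | (2E)-1-{2-hydroxy-6-[(4-methoxybenzyl)oxy]-3-[(2R)-5-methyl-2-(prop-1-en-2-yl)-5-(triethylsilyloxy)hexyl]-4-(triisopropylsilyloxy)phenyl}-3-[2-methoxy-4-(triisopropylsilyloxy)phenyl]prop-2-en-1-one | C=C(C)[C@H](CCC(C)(C)O[Si](CC)(CC)CC)Cc1c(O)c(C(=O)/C=C/c2ccc(O[Si](C(C)C)(C(C)C)C(C)C)cc2OC)c(OCc2ccc(OC)cc2)cc1O[Si](C(C)C)(C(C)C)C(C)C | intermediate
26 | (2S)-5-[(4-methoxybenzyl)oxy]-2-[2-methoxy-4-(triisopropylsilyloxy)phenyl]-8-[(2R)-5-methyl-2-(prop-1-en-2-yl)-5-(triethylsilyloxy)hexyl]-7-(triisopropylsilyloxy)-2,3-dihydro-4H-chromen-4-one | C=C(C)[C@H](CCC(C)(C)O[Si](CC)(CC)CC)Cc1c(O[Si](C(C)C)(C(C)C)C(C)C)cc(OCc2ccc(OC)cc2)c2c1O[C@H](c1ccc(O[Si](C(C)C)(C(C)C)C(C)C)cc1OC)CC2=O | intermediate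
27 | (2S)-5-hydroxy-2-[2-methoxy-4-(triisopropylsilyloxy)phenyl]-8-[(2R)-5-methyl-2-(prop-1-en-2-yl)-5-(triethylsilyloxy)hexyl]-7-(triisopropylsilyloxy)-2,3-dihydro-4H-chromen-4-one | C=C(C)[C@H](CCC(C)(C)O[Si](CC)(CC)CC)Cc1c(O[Si](C(C)C)(C(C)C)C(C)C)cc(O)c2c1O[C@H](c1ccc(O[Si](C(C)C)(C(C)C)C(C)C)cc1OC)CC2=O | intermediate
28 | (2S)-5,7-dihydroxy-2-(4-hydroxy-2-methoxyphenyl)-8-[(2R)-5-hydroxy-5-methyl-2-(prop-1-en-2-yl)hexyl]-2,3-dihydro-4H-chromen-4-one | C=C(C)[C@H](CCC(C)(C)O)Cc1c(O)cc(O)c2c1O[C@H](c1ccc(O)cc1OC)CC2=O | target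

## Step count and least certain steps

Total: 16 steps. Longest linear sequence: 13 steps (steps 1–7, 9, 10, 13–16).

**Step 9 (key step).** The donor-stabilised cyclobutenone 13 may open only at a temperature at which the siloxyalkyne 10 undergoes 1,3-silyl migration to a silylketene. The vinylketene may also be lost to dimerisation and to acylation of the product phenol.
Fallback: generate the same ketene by elimination instead of ring strain release. It sets out from 12 and comes back at 18 through 14. Phosphine-catalysed conjugate addition of 12 to ethyl but-2-ynoate F1 would give ethyl (2E)-3-[(4-methoxybenzyl)oxy]but-2-enoate F2. Saponification would give (2E)-3-[(4-methoxybenzyl)oxy]but-2-enoic acid F3. The neutral chlorinating agent 1-chloro-N,N,2-trimethylprop-1-en-1-amine would convert F3 into (2E)-3-[(4-methoxybenzyl)oxy]but-2-enoyl chloride F4. Triethylamine, acting on F4 at room temperature in the presence of 10, should effect 1,4-dehydrochlorination to 14, which is trapped as 15. Warming to about 80 °C would then carry 15 through 16 and 17 to 18.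

**Step 14.** Facial selectivity in the C–O bond formation may be poor on this hindered, doubly ortho-substituted chalcone. Configuration may also erode through reversible ring opening under the basic catalyst.
Fallback: separate C–O bond formation from stereoselection. It sets out from 25 and comes back at 26. An achiral tertiary amine (DABCO, toluene) would close 25 to a mixture of 26 and its C2 epimer F5. Noyori transfer hydrogenation with the enantiomer of RuCl(p-cymene)[TsDPEN] that is matched to the 2R series (HCO2H/Et3N) should then reduce F5 to the cis-flavan-4-ol F6 and leave 26. The two differ in polarity enough to be separated.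

**Step 10.** Substitution may occur at C6 (para to the hydroxyl), a second bromine may enter, or the very electron-rich ring may be oxidised.
Fallback: use an ortho-specific magnesium-templated reaction and build the ketone from an aldehyde. It sets out from 18 and comes back at 25, bypassing 19 and 23. Casnati–Skattebøl formylation (MgCl2, Et3N, paraformaldehyde, THF, reflux) can only reach C4a and would give 2-hydroxy-6-[(4-methoxybenzyl)oxy]-3-[(2R)-5-methyl-2-(prop-1-en-2-yl)-5-(triethylsilyloxy)hexyl]-4-(triisopropylsilyloxy)benzaldehyde F7. MeMgBr would give the 1-arylethanol F8, and MnO2 the 2-hydroxyacetophenone F9. Aldol addition of F9 (LiHMDS, THF, −78 °C) to aldehyde 21 would give the β-hydroxy ketone F10, which is dehydrated (MsCl, Et3N) to 25.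

**Step 8.** The benzylic alcohol may ionise and self-etherify under the acid catalyst, or the strained vinylogous ester may be cleaved, so that the exchange stalls.
Fallback: form the enol ether by alkylation of the dione instead of exchange. It sets out from 11 and comes back at 13. Cold dilute hydrochloric acid would hydrolyse 11 to cyclobutane-1,3-dione F11, whose acidic enol should undergo Mitsunobu O-alkylation with 12 (PPh3, DIAD, THF).

## Further compounds

F1 | step 9 | ethyl but-2-ynoate (purchased) | CC#CC(=O)OCC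
F2 | step 9 | ethyl (2E)-3-[(4-methoxybenzyl)oxy]but-2-enoate | CCOC(=O)/C=C(\C)OCc1ccc(OC)cc1
F3 | step 9 | (2E)-3-[(4-methoxybenzyl)oxy]but-2-enoic acid | O=C(O)/C=C(\C)OCc1ccc(OC)cc1
F4 | step 9 | (2E)-3-[(4-methoxybenzyl)oxy]but-2-enoyl chloride | O=C(Cl)/C=C(\C)OCc1ccc(OC)cc1
F5 | step 14 | (2R)-5-[(4-methoxybenzyl)oxy]-2-[2-methoxy-4-(triisopropylsilyloxy)phenyl]-8-[(2R)-5-methyl-2-(prop-1-en-2-yl)-5-(triethylsilyloxy)hexyl]-7-(triisopropylsilyloxy)-2,3-dihydro-4H-chromen-4-one (C2 epimer of 26) | C=C(C)[C@H](CCC(C)(C)O[Si](CC)(CC)CC)Cc1c(O[Si](C(C)C)(C(C)C)C(C)C)cc(OCc2ccc(OC)cc2)c2c1O[C@@H](c1ccc(O[Si](C(C)C)(C(C)C)C(C)C)cc1OC)CC2=O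
F6 | step 14 | (2R,4R)-5-[(4-methoxybenzyl)oxy]-2-[2-methoxy-4-(triisopropylsilyloxy)phenyl]-8-[(2R)-5-methyl-2-(prop-1-en-2-yl)-5-(triethylsilyloxy)hexyl]-7-(triisopropylsilyloxy)-3,4-dihydro-2H-chromen-4-ol (2,4-cis) | C=C(C)[C@H](CCC(C)(C)O[Si](CC)(CC)CC)Cc1c(O[Si](C(C)C)(C(C)C)C(C)C)cc(OCc2ccc(OC)cc2)c2c1O[C@@H](c1ccc(O[Si](C(C)C)(C(C)C)C(C)C)cc1OC)C[C@H]2O
F7 | step 10 | 2-hydroxy-6-[(4-methoxybenzyl)oxy]-3-[(2R)-5-methyl-2-(prop-1-en-2-yl)-5-(triethylsilyloxy)hexyl]-4-(triisopropylsilyloxy)benzaldehyde | C=C(C)[C@H](CCC(C)(C)O[Si](CC)(CC)CC)Cc1c(O)c(C=O)c(OCc2ccc(OC)cc2)cc1O[Si](C(C)C)(C(C)C)C(C)C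
F8 | step 10 | 2-(1-hydroxyethyl)-3-[(4-methoxybenzyl)oxy]-6-[(2R)-5-methyl-2-(prop-1-en-2-yl)-5-(triethylsilyloxy)hexyl]-5-(triisopropylsilyloxy)phenol, both carbinol epimers | C=C(C)[C@H](CCC(C)(C)O[Si](CC)(CC)CC)Cc1c(O)c(C(C)O)c(OCc2ccc(OC)cc2)cc1O[Si](C(C)C)(C(C)C)C(C)C
F9 | step 10 | 1-{2-hydroxy-6-[(4-methoxybenzyl)oxy]-3-[(2R)-5-methyl-2-(prop-1-en-2-yl)-5-(triethylsilyloxy)hexyl]-4-(triisopropylsilyloxy)phenyl}ethan-1-one | C=C(C)[C@H](CCC(C)(C)O[Si](CC)(CC)CC)Cc1c(O)c(C(C)=O)c(OCc2ccc(OC)cc2)cc1O[Si](C(C)C)(C(C)C)C(C)C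
F10 | step 10 | 3-hydroxy-1-{2-hydroxy-6-[(4-methoxybenzyl)oxy]-3-[(2R)-5-methyl-2-(prop-1-en-2-yl)-5-(triethylsilyloxy)hexyl]-4-(triisopropylsilyloxy)phenyl}-3-[2-methoxy-4-(triisopropylsilyloxy)phenyl]propan-1-one, both carbinol epimers | C=C(C)[C@H](CCC(C)(C)O[Si](CC)(CC)CC)Cc1c(O)c(C(=O)CC(O)c2ccc(O[Si](C(C)C)(C(C)C)C(C)C)cc2OC)c(OCc2ccc(OC)cc2)cc1O[Si](C(C)C)(C(C)C)C(C)C
F11 | step 8 | cyclobutane-1,3-dione | O=C1CC(=O)C1
A1 | alternative 1 | (2S)-2-[4-(tert-butyldimethylsilyloxy)-2-methoxyphenyl]-5,7-dihydroxy-8-[(2R)-5-methyl-2-(prop-1-en-2-yl)-5-(triethylsilyloxy)hexyl]-2,3-dihydro-4H-chromen-4-one | C=C(C)[C@H](CCC(C)(C)O[Si](CC)(CC)CC)Cc1c(O)cc(O)c2c1O[C@H](c1ccc(O[Si](C)(C)C(C)(C)C)cc1OC)CC2=O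
A2 | alternative 1 | 6-{(3R)-1-[(2S)-2-[4-(tert-butyldimethylsilyloxy)-2-methoxyphenyl]-4-oxo-3,4-dihydro-2H-pyran-6-yl]-6-methyl-3-(prop-1-en-2-yl)-6-(triethylsilyloxy)heptyl}-2,2-dimethyl-4H-1,3-dioxin-4-one, both C1 epimers of the heptyl chain | CC1(C)OC(=O)C=C(O1)C(C[C@H](C(C)=C)CCC(C)(C)O[Si](CC)(CC)CC)C1=CC(=O)C[C@@H](c2ccc(O[Si](C)(C)C(C)(C)C)cc2OC)O1
A3 | alternative 2 | (2S,4S)-7-(tert-butyldimethylsilyloxy)-2-(4-hydroxy-2-methoxyphenyl)-4-methoxy-8-[(2R)-5-methyl-2-(prop-1-en-2-yl)-5-(triethylsilyloxy)hexyl]-5-(triisopropylsilyloxy)-3,4-dihydro-2H-chromene (2,4-cis) | C=C(C)[C@H](CCC(C)(C)O[Si](CC)(CC)CC)Cc1c(O[Si](C)(C)C(C)(C)C)cc(O[Si](C(C)C)(C(C)C)C(C)C)c2c1O[C@H](c1ccc(O)cc1OC)C[C@@H]2OC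
A4 | alternative 2 | 3-(tert-butyldimethylsilyloxy)-6-(dimethoxymethyl)-2-[(2R)-5-methyl-2-(prop-1-en-2-yl)-5-(triethylsilyloxy)hexyl]-5-(triisopropylsilyloxy)phenol | C=C(C)[C@H](CCC(C)(C)O[Si](CC)(CC)CC)Cc1c(O[Si](C)(C)C(C)(C)C)cc(O[Si](C(C)C)(C(C)C)C(C)C)c(C(OC)OC)c1O
A5 | alternative 2 | 4-ethenyl-3-methoxyphenol | C=Cc1ccc(O)cc1OC
A6 | alternative 3 | 7-(tert-butyldimethylsilyloxy)-2-[4-(tert-butyldimethylsilyloxy)-2-methoxyphenyl]-8-[(2R)-5-methyl-2-(prop-1-en-2-yl)-5-(triethylsilyloxy)hexyl]-5-(triisopropylsilyloxy)-4H-chromen-4-one | C=C(C)[C@H](CCC(C)(C)O[Si](CC)(CC)CC)Cc1c(O[Si](C)(C)C(C)(C)C)cc(O[Si](C(C)C)(C(C)C)C(C)C)c2c1OC(c1ccc(O[Si](C)(C)C(C)(C)C)cc1OC)=CC2=O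
A7 | alternative 3 | 3-(tert-butyldimethylsilyloxy)-6-iodo-2-[(2R)-5-methyl-2-(prop-1-en-2-yl)-5-(triethylsilyloxy)hexyl]-5-(triisopropylsilyloxy)phenol | C=C(C)[C@H](CCC(C)(C)O[Si](CC)(CC)CC)Cc1c(O[Si](C)(C)C(C)(C)C)cc(O[Si](C(C)C)(C(C)C)C(C)C)c(I)c1O
A8 | alternative 3 | tert-butyl(4-ethynyl-3-methoxyphenoxy)dimethylsilane | C#Cc1ccc(O[Si](C)(C)C(C)(C)C)cc1OC
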